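Longipinane numbering is used (C1 ketone, C2=C3, cyclobutane C4–C5–C11–C10, bridge C6–C9). Everything rests on disconnecting the enone bond C2–C3 of ring C1–C2–C3–C4–C10–C11. Without that bond the core is a bicyclo[4.1.1]octane whose mirror plane (through C5, C10 and the C6–C9 bridge) interchanges C4 and C11. The key step, a chiral-amine-catalysed desymmetrising intramolecular aldol condensation, forms C2–C3, closes the bicyclo[3.1.1]heptenone and fixes the absolute configuration of all four cyclobutane stereocentres in one operation. Its precursor is the achiral 4,11-diacetyl bicyclic enone 27, on which racemic intermediates made from 2-methylcyclopentenone converge.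

Key step: step 10

Remark: numbering is C1(=O)–C2H=C3(CH3)–C4H–C5H–C6(CH3)2–C7H(O)–C8H2–C9H(O)–C10(CH3)–C11H, with further bonds C11–C1, C4–C10 and C5–C11. Compounds 4–24 and 26 are racemic; their SMILES show one enantiomer only, to define the relative configuration. Both enantiomers give the same achiral diketone 27.

Step 1
Reactants: 1 2-methylcyclopent-2-en-1-one; 2 isopropenylmagnesium bromide (CH2=C(CH3)MgBr); 3 chlorotrimethylsilane
Product: 4 racemic silyl enol ether
Conditions: CuBr·SMe2 (10 mol%), Me3SiCl, THF, −78 °C; Et3N, pentane, filtration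
Reagents that add atoms: isopropenylmagnesium bromide CC(=C)[Mg]Br; chlorotrimethylsilane C[Si](C)(C)Cl
Why: Copper-catalysed conjugate addition of the alkenyl Grignard reagent with silyl trapping gives the regiodefined tetrasubstituted enol silane; the new centre (future C4) is formed as a racemate, which is harmless because chirality is erased at 27.

Step 2
Reactants: 4 racemic silyl enol ether; 5 trimethyl orthoformate
Product: 6 racemic keto acetal
Conditions: Me3SiOTf (10 mol%), CH2Cl2, −78 °C
Reagents that add atoms: trimethyl orthoformate COC(OC)OC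
Why: Mukaiyama-type alkylation of the enol silane by the dimethoxycarbenium ion creates the quaternary centre (future C10); the electrophile should enter anti to the neighbouring isopropenyl group, placing the methyl cis to it.

Step 3
Reactants: 6 racemic keto acetal
Product: 8 racemic cyclopentenone, via lithium enolate 7 (not isolated)
Conditions: LiN(i-Pr)2, THF, −78 °C; then N-tert-butylbenzenesulfinimidoyl chloride, −78 °C
Reagents that add atoms: none
Why: The enolate can form only on the CH2 side (the other α-carbon is quaternary), and its one-pot dehydrogenation with the sulfinimidoyl chloride (an alternative to Saegusa–Ito oxidation) gives the C5=C11 enone.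

Step 4
Reactants: 8 racemic cyclopentenone; 9 isobutyronitrile; 10 methyllithium; 11 water
Product: 14 racemic diketone acetal, via cyano enolate 12 (not isolated), via lithio ketimine 13 (not isolated)
Conditions: 9, LiN(i-Pr)2, THF, −78 °C; add 8, DMPU, −78 → −30 °C; then MeLi (3 equiv), 0 °C → rt; AcOH/H2O/THF, 0 °C → rt
Reagents that add atoms: isobutyronitrile CC(C)C#N; methyllithium [Li]C; water O
Why: Michael addition of the tertiary nitrile anion should occur at C5 anti to the adjacent isopropenyl group (cis to the acetal); the resulting lithium enolate protects the ring ketone while MeLi adds once to the nitrile, and mild hydrolysis of the ketimine gives the methyl ketone (C7, C8).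

Step 5
Reactants: 14 racemic diketone acetal
Product: 16 racemic bicyclo[4.2.1]nonenedione, via keto aldehyde 15 (not isolated)
Conditions: TsOH·H2O (10 mol%), acetone/H2O, rt; then benzene, 80 °C, Dean–Stark
Reagents that add atoms: none
Why: Acid unmasks the neopentyl aldehyde (C9), which undergoes intramolecular aldol condensation (7-enolexo) with the methyl ketone across the cis-1,3 positions of the cyclopentanone to close the seven-membered ring; the competing aldol onto the ring ketone cannot dehydrate (bridgehead alkene) and is reversible.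

Step 6
Reactants: 16 racemic bicyclo[4.2.1]nonenedione; 17 4-acetamidobenzenesulfonyl azide
Product: 19 racemic diazo ketone, via trifluoroacetyl ketone 18 (not isolated)
Conditions: LiN(SiMe3)2, THF, −78 °C; CF3CO2CH2CF3; aq. HCl; then 17, Et3N, H2O, MeCN, rt
Reagents that add atoms: 4-acetamidobenzenesulfonyl azide CC(=O)Nc1ccc(cc1)S(=O)(=O)N=[N+]=[N-]
Why: Only the ring CH2 (future C11) is enolisable (C10 is quaternary, the bridge enone has no α- or γ-hydrogen), so trifluoroacetylation followed by deacylative Regitz diazo transfer should be regiospecific.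

Step 7
Reactants: 19 racemic diazo ketone; 11 water
Product: 21 racemic cyclobutane acid, via ketene 20 (not isolated)
Conditions: hν (LED, 400–450 nm), THF/H2O 10:1, rt
Reagents that add atoms: water O
Why: Photochemical Wolff rearrangement with migration of the quaternary C10 (retention) contracts the two-carbon bridge to the cyclobutane C4–C5–C11–C10 and water traps the ketene; the C11 configuration is not critical because it is epimerisable and only the anti isomer reacts in step 10, and long-wavelength light spares the enone.

Step 8
Reactants: 21 racemic cyclobutane acid; 22 dimethylzinc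
Product: 24 racemic methyl ketone, via acid chloride 23 (not isolated)
Conditions: (COCl)2, DMF (cat.), CH2Cl2, 0 °C → rt; evaporate; Me2Zn, Pd(PPh3)4 (5 mol%), THF, 0 °C → rt
Reagents that add atoms: dimethylzinc C[Zn]C
Why: Negishi acylation of the acid chloride installs the C2 methyl chemoselectively, since the organozinc reagent does not attack the bridge enone as MeLi or MeMgBr would.

Step 9
Reactants: 24 racemic methyl ketone; 25 ozone
Product: 27 meso diketone, via ozonide 26 (not isolated)
Conditions: O3 (1 equiv), CH2Cl2, −78 °C; Me2S, −78 °C → rt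
Reagents that add atoms: ozone [O-][O+]=O
Why: Ozonolysis should cleave the electron-rich 1,1-disubstituted alkene much faster than the conjugated bridge enone, unveiling the second acetyl group (C3, C12) and with it the mirror plane, so that 27 is achiral.

Step 10
Reactants: 27 meso diketone
Product: 29 tricyclic dienedione, via ketol 28 (not isolated)
Conditions: 9-amino-9-deoxy-epi-quinine (20 mol%; the quinidine-derived pseudo-enantiomer if the opposite sense is found), AcOH (60 mol%), toluene, 0 °C → rt
Reagents that add atoms: none
Why: The primary amine condenses with one acetyl group to an enamine whose carbon C2 attacks the carbonyl carbon C3 of the other acetyl group, held 1,3-diaxially across the cyclobutane, and the ketol loses water to give the C2=C3 enone. The closest known reaction type is the amine-catalysed enantiogroup-differentiating intramolecular aldol condensation of 4-substituted heptane-2,6-diones to 3-methylcyclohex-2-enones (Hajos–Parrish–Eder–Sauer–Wiechert family). The six-membered ring C1–C2–C3–C4–C10–C11 is closed in a 6-(enolexo)-exo-trig mode. No stereocentre is created at the new bond, but C4, C5, C10 and C11 at this moment have their absolute configuration set by the catalyst's choice between the two enantiotopic acetyl groups. Group selectivity is thus the only selectivity needed; the substrate secures chemoselectivity, because the bridge enone has no enolisable hydrogen and a neopentyl β-carbon, and only the anti,anti-diacetyl arrangement, reached by epimerisation under the same conditions, can close.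

Step 11
Reactants: 29 tricyclic dienedione; 30 bis(pinacolato)diboron; 31 sodium perborate (NaBO3·4H2O)
Product: 33 hydroxy ketone, via boryl ketone 32 (not isolated)
Conditions: CuCl (5 mol%), NaOt-Bu (10 mol%), (R,R)-2,3-bis(tert-butylmethylphosphino)quinoxaline (6 mol%; or its enantiomer, whichever gives 9R), B2pin2, MeOH (2 equiv), THF, 0 °C; then NaBO3·4H2O, THF/H2O, rt
Reagents that add atoms: sodium perborate [Na+].[O-]OB=O
Why: Copper-catalysed asymmetric conjugate borylation should attack the β-monosubstituted bridge enone at C9 rather than the fully substituted C3 of the bicyclo[3.1.1]heptenone, the chiral copper–boryl complex (not the nearly symmetric substrate) choosing the face, and perborate oxidation with retention gives the 9-carbinol.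

Step 12
Reactants: 33 hydroxy ketone; 34 (E)-2-methylbut-2-enal
Product: 35 hydroxy tiglate
Conditions: SmI2 (30 mol%), 34 (6 equiv), THF, −10 °C
Reagents that add atoms: (E)-2-methylbut-2-enal C/C=C(\C)C=O
Why: Evans–Tishchenko reduction: the samarium-bound hemiacetal formed from O9 and the aldehyde delivers hydride intramolecularly to the C7 ketone, which sets the 7,9-anti (trans) relationship and leaves the tigloyl group on O9 in the same operation.

Step 13
Reactants: 35 hydroxy tiglate; 36 3-methylbut-2-enoyl chloride
Product: 37 target diester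
Conditions: pyridine, 4-(dimethylamino)pyridine (10 mol%), CH2Cl2, 0 °C → rt
Reagents that add atoms: 3-methylbut-2-enoyl chloride CC(C)=CC(Cl)=O
Why: DMAP-catalysed acylation of the remaining hindered C7 hydroxyl with the acid chloride, with pyridine instead of a trialkylamine to avoid deconjugation through the vinylketene, completes the target.

Compound list
1 | 2-methylcyclopent-2-en-1-one | CC1=CCCC1=O | starting material
2 | isopropenylmagnesium bromide | CC(=C)[Mg]Br | starting material
3 | chlorotrimethylsilane | C[Si](C)(C)Cl | starting material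
4 | (±)-trimethyl{[2-methyl-3-(prop-1-en-2-yl)cyclopent-1-en-1-yl]oxy}silane | C[Si](C)(C)OC1=C(C)[C@@H](C(C)=C)CC1 | intermediate
5 | trimethyl orthoformate | COC(OC)OC | starting material
6 | (±)-2-(dimethoxymethyl)-2-methyl-3-(prop-1-en-2-yl)cyclopentan-1-one; acetal trans, methyl cis to isopropenyl | O=C1CC[C@H](C(C)=C)[C@@]1(C)C(OC)OC | intermediate
7 | lithium enolate of 6 (C1=C5 of the cyclopentanone) | [Li]OC1=CC[C@H](C(C)=C)[C@@]1(C)C(OC)OC | intermediate (not isolated)
8 | (±)-5-(dimethoxymethyl)-5-methyl-4-(prop-1-en-2-yl)cyclopent-2-en-1-one; acetal trans to isopropenyl | O=C1C=C[C@H](C(C)=C)[C@@]1(C)C(OC)OC | intermediate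
9 | isobutyronitrile (2-methylpropanenitrile) | CC(C)C#N | starting material
10 | methyllithium | [Li]C | starting material
11 | water | O | starting material
12 | lithium enolate of the 1,4-adduct; 2-cyanopropan-2-yl group trans to isopropenyl, cis to the acetal | [Li]OC1=C[C@@H](C(C)(C)C#N)[C@H](C(C)=C)[C@@]1(C)C(OC)OC | intermediate (not isolated)
13 | dilithio species: ring enolate and N-lithio ketimine from MeLi addition to the nitrile of 12 | [Li]OC1=C[C@@H](C(C)(C)C(C)=N[Li])[C@H](C(C)=C)[C@@]1(C)C(OC)OC | intermediate (not isolated)
14 | (±)-2-(dimethoxymethyl)-2-methyl-4-(2-methyl-3-oxobutan-2-yl)-3-(prop-1-en-2-yl)cyclopentan-1-one; 2-acetal and 4-substituent cis, both trans to 3-isopropenyl | O=C1C[C@@H](C(C)(C)C(C)=O)[C@H](C(C)=C)[C@@]1(C)C(OC)OC | intermediate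
15 | (±)-1-methyl-3-(2-methyl-3-oxobutan-2-yl)-5-oxo-2-(prop-1-en-2-yl)cyclopentane-1-carbaldehyde; same relative configuration as 14 | O=C1C[C@@H](C(C)(C)C(C)=O)[C@H](C(C)=C)[C@@]1(C)C=O | intermediate (not isolated)
16 | (±)-2,2,6-trimethyl-9-(prop-1-en-2-yl)bicyclo[4.2.1]non-4-ene-3,7-dione; isopropenyl on C9 anti to the C2–C5 bridge | O=C1C[C@@H]2[C@H](C(C)=C)[C@@]1(C)C=CC(=O)C2(C)C | intermediate
17 | 4-acetamidobenzenesulfonyl azide | CC(=O)Nc1ccc(cc1)S(=O)(=O)N=[N+]=[N-] | starting material
18 | 8-(trifluoroacetyl) derivative of 16 (C8 configuration undefined) | O=C1C(C(=O)C(F)(F)F)[C@@H]2[C@H](C(C)=C)[C@@]1(C)C=CC(=O)C2(C)C | intermediate (not isolated)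
19 | (±)-8-diazo-2,2,6-trimethyl-9-(prop-1-en-2-yl)bicyclo[4.2.1]non-4-ene-3,7-dione | O=C1C(=[N+]=[N-])[C@@H]2[C@H](C(C)=C)[C@@]1(C)C=CC(=O)C2(C)C | intermediate
20 | ketene: (±)-2,2,6-trimethyl-7-(oxomethylidene)-8-(prop-1-en-2-yl)bicyclo[4.1.1]oct-4-en-3-one | O=C=C1[C@@H]2[C@H](C(C)=C)[C@@]1(C)C=CC(=O)C2(C)C | intermediate (not isolated)
21 | (±)-2,2,6-trimethyl-3-oxo-8-(prop-1-en-2-yl)bicyclo[4.1.1]oct-4-ene-7-carboxylic acid; CO2H and isopropenyl both anti to the C2–C5 bridge (the C7 epimer may accompany it) | OC(=O)[C@@H]1[C@@H]2[C@H](C(C)=C)[C@@]1(C)C=CC(=O)C2(C)C | intermediate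
22 | dimethylzinc | C[Zn]C | starting material
23 | acid chloride of 21 | ClC(=O)[C@@H]1[C@@H]2[C@H](C(C)=C)[C@@]1(C)C=CC(=O)C2(C)C | intermediate (not isolated)
24 | (±)-7-acetyl-2,2,6-trimethyl-8-(prop-1-en-2-yl)bicyclo[4.1.1]oct-4-en-3-one; both substituents anti to the C2–C5 bridge | CC(=O)[C@@H]1[C@@H]2[C@H](C(C)=C)[C@@]1(C)C=CC(=O)C2(C)C | intermediate
25 | ozone | [O-][O+]=O | starting material
26 | secondary ozonide (3-methyl-1,2,4-trioxolan-3-yl group in place of the isopropenyl group of 24) | CC(=O)[C@@H]1[C@@H]2[C@H](C3(C)OOCO3)[C@@]1(C)C=CC(=O)C2(C)C | intermediate (not isolated)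
27 | meso-7,8-diacetyl-2,2,6-trimethylbicyclo[4.1.1]oct-4-en-3-one; both acetyl groups anti to the C2–C5 bridge, achiral (acetyls on C4 and C11 in longipinane numbering) | CC(=O)[C@@H]1[C@@H]2[C@H](C(C)=O)[C@@]1(C)C=CC(=O)C2(C)C | intermediate
28 | ketol: 3-hydroxy-2,3-dihydro derivative of 29 (C3 configuration undefined) | C1=CC(=O)C(C)(C)[C@@H]2[C@H]3C(=O)CC(C)(O)[C@@H]2[C@]31C | intermediate (not isolated)
29 | (4R,5S,10R,11R)-longipina-2,8-diene-1,7-dione | C1=CC(=O)C(C)(C)[C@@H]2[C@H]3C(=O)C=C(C)[C@@H]2[C@]31C | intermediate
30 | bis(pinacolato)diboron | CC1(C)OB(OC1(C)C)B2OC(C)(C)C(C)(C)O2 | starting material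
31 | sodium perborate (NaBO3·4H2O, drawn as the anhydrous monomer) | [Na+].[O-]OB=O | starting material
32 | 9-(4,4,5,5-tetramethyl-1,3,2-dioxaborolan-2-yl) analogue of 33 (boron in the place of the C9 oxygen) | CC1(C)OB(OC1(C)C)[C@@H]2CC(=O)C(C)(C)[C@@H]3[C@H]4C(=O)C=C(C)[C@@H]3[C@]42C | intermediate (not isolated)
33 | (4R,5S,9R,10R,11R)-9-hydroxylongipin-2-ene-1,7-dione | O[C@@H]1CC(=O)C(C)(C)[C@@H]2[C@H]3C(=O)C=C(C)[C@@H]2[C@]31C | intermediate
34 | (E)-2-methylbut-2-enal (tiglic aldehyde) | C/C=C(\C)C=O | starting material
35 | (4R,5S,7R,9R,10R,11R)-7-hydroxy-1-oxolongipin-2-en-9-yl (E)-2-methylbut-2-enoate | C/C=C(\C)C(=O)O[C@@H]1C[C@@H](O)C(C)(C)[C@@H]2[C@H]3C(=O)C=C(C)[C@@H]2[C@]31C | intermediate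
36 | 3-methylbut-2-enoyl chloride (senecioyl chloride) | CC(C)=CC(Cl)=O | starting material
37 | (4R,5S,7R,9R,10R,11R)-7-(3-methylbut-2-enoyloxy)-1-oxolongipin-2-en-9-yl (E)-2-methylbut-2-enoate | C/C=C(\C)C(=O)O[C@@H]1C[C@@H](OC(=O)C=C(C)C)C(C)(C)[C@@H]2[C@H]3C(=O)C=C(C)[C@@H]2[C@]31C | target

Total step count: 13. Longest linear sequence: 13 steps (fully linear from 1).

Steps most likely to fail

Step 10. The catalyst may discriminate poorly between the two enantiotopic acetyl groups, or closure of the strained bicyclo[3.1.1]heptenone may be sluggish. The fallback sets out from 27. Aldol condensation with an achiral amine salt (pyrrolidine/AcOH, toluene, rt to 60 °C) would give the racemate, that is 29 together with the enantiomeric dienedione F1. The copper-catalysed borylation–oxidation of step 11 then serves as a catalyst-controlled resolution. 29 gives 33, whereas F1 gives the diastereomeric hydroxy ketone F2 (same C9 configuration on the mirror-image core), which is removed by chromatography. The route is rejoined at 33.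

Step 12. The β-hydroxy ketone may open by retro-aldol reaction, or the conjugated aldehyde may fail to transfer hydride. The fallback sets out from 33. Hydroxyl-directed reduction with Me4NBH(OAc)3 (MeCN/AcOH, −30 °C, Evans–Saksena reduction) should give the anti-diol F3. Mono-acylation with (E)-2-methylbut-2-enoyl chloride (1 equiv, pyridine, CH2Cl2, −20 °C) at the less hindered O9 (O7 is flanked by the gem-dimethyl carbon C6) comes back at 35. The regioisomeric ester would be separated and recycled by hydrolysis.

Step 4. The nitrile anion may deprotonate the enone at the γ-position instead of adding, or MeLi may add incompletely to the hindered nitrile. The fallback sets out from 8. Stork enamine Michael addition of 4-(2-methylprop-1-en-1-yl)morpholine (MeCN, reflux; then aqueous AcOH) should give the keto aldehyde F4, again anti to the isopropenyl group. Aldehyde-selective methylation with MeTi(Oi-Pr)3 (THF, −30 °C) gives the carbinol F5. Oxidation with Dess–Martin periodinane comes back at 14.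

Further compounds
F1 | step 10 | (4S,5R,10S,11S)-longipina-2,8-diene-1,7-dione (enantiomer of 29) | C1=CC(=O)C(C)(C)[C@H]2[C@@H]3C(=O)C=C(C)[C@H]2[C@@]31C
F2 | step 10 | (4S,5R,9R,10S,11S)-9-hydroxylongipin-2-ene-1,7-dione (diastereomer of 33) | O[C@@H]1CC(=O)C(C)(C)[C@H]2[C@@H]3C(=O)C=C(C)[C@H]2[C@@]31C
F3 | step 12 | (4R,5S,7R,9R,10R,11R)-7,9-dihydroxylongipin-2-en-1-one | O[C@@H]1C[C@@H](O)C(C)(C)[C@@H]2[C@H]3C(=O)C=C(C)[C@@H]2[C@]31C
F4 | step 4 | (±)-2-[3-(dimethoxymethyl)-3-methyl-4-oxo-2-(prop-1-en-2-yl)cyclopentyl]-2-methylpropanal; relative configuration as in 14 | O=C1C[C@@H](C(C)(C)C=O)[C@H](C(C)=C)[C@@]1(C)C(OC)OC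
F5 | step 4 | (±)-2-(dimethoxymethyl)-4-(3-hydroxy-2-methylbutan-2-yl)-2-methyl-3-(prop-1-en-2-yl)cyclopentan-1-one; carbinol configuration undefined | O=C1C[C@@H](C(C)(C)C(C)O)[C@H](C(C)=C)[C@@]1(C)C(OC)OC
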